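Labdane numbering is used throughout.

- **Cuts:** the malonate ester C–O bond; then C13–C16 and C14–C15 of the side chain (back to a terminal alkyne); then C8=C17 (back to a C8 ketone); then both ring-B bonds C6–C7 and C9–C10 at once.
- **Enabling feature:** in ring B the methylene-bearing C8 lies between C7 and C9, so C7–C8–C9 maps onto the two α-carbons and the carbonyl of a 3-oxoglutarate (a 1,3-dinucleophile). C6–C5–C10 is the allyl unit of ring A (β-cyclogeranyl cation, then the protonated ring alkene: a 1,3-dielectrophile).
- **Forward order:** ring A is bought as β-cyclocitral. Ring B is closed onto it in one cationic [3+3] operation by a 3-oxoglutarate that already carries C11–C14 as a but-3-ynyl group on C9. The two esters are then removed, C17 is added, the alkyne is extended to the E allylic alcohol, and the malonate goes on last.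
- **Stereochemistry:** the trans ring fusion (C5, C10) comes from the chair ring closure and C9 from equilibration next to the C8 ketone. The absolute configuration comes from a sulfoximine resolution merged with the methylenation, and the E alkene from syn carboalumination.

Key step: step 3

Remark: 7 and 8 are racemates (the ring alkene is protonated without facial bias); their names carry rac and their SMILES show the enantiomer that step 5 carries forward.

Step 1
Reactants: 1 β-cyclocitral (2,6,6-trimethylcyclohex-1-ene-1-carbaldehyde)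
Product: 2 β-cyclogeraniol [(2,6,6-trimethylcyclohex-1-en-1-yl)methanol]
Conditions: NaBH4, MeOH, 0 °C
Reagents that add atoms: none
Why: Borohydride 1,2-reduction of the hindered conjugated aldehyde (carbonyl reduction); no stereocentre is formed.

Step 2
Reactants: 3 dimethyl 3-oxopentanedioate; 4 4-bromobut-1-yne
Product: 5 dimethyl 2-(but-3-yn-1-yl)-3-oxopentanedioate
Conditions: 3 (2 equiv), K2CO3, NaI (cat.), DMF, 50 °C
Reagents that add atoms: none
Why: Enolate C-alkylation of an active methylene compound (acetoacetic-ester-type alkylation), in which the excess of 3 suppresses double alkylation and the new α-centre is labile, racemic and consumed in step 3.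

Step 3
Reactants: 2 β-cyclogeraniol; 5 dimethyl 2-(but-3-yn-1-yl)-3-oxopentanedioate
Product: 7 rac-dimethyl (4aR,8aR)-1-(but-3-yn-1-yl)-5,5,8a-trimethyl-2-oxodecahydronaphthalene-1,3-dicarboxylate (trans-fused; epimer mixture at C-1 and C-3), via monocyclic keto diester 6 (not isolated)
Conditions: 5 and SnCl4 (2.5 equiv), CH2Cl2, −78 °C, slow addition of 2, then 0 °C
Reagents that add atoms: none
Why: Proposed new method: SnCl4 ionises the allylic alcohol 2 to the β-cyclogeranyl cation, which the tin-chelated enol of 5 captures at its primary terminus through the unsubstituted α-carbon (C6–C7, giving 6); the protic acid released then protonates the tetrasubstituted ring alkene of 6 reversibly at C5, and the tin-chelated enol of the second β-keto ester unit attacks the tertiary C10 cation (C9–C10, creating the quaternary carbon). The closest known reaction types are the Lewis-acid dehydrative C-allylation of β-keto esters with allylic alcohols and the SnCl4-mediated β-keto-ester-terminated cation–olefin cyclisation of 5-(2,6,6-trimethylcyclohexenyl)-3-oxopentanoates, which have not been run as one cascade or with an α-substituted terminator. Ring B closes in a 6-endo fashion with respect to the enol double bond (6-(enolendo) attack on the cation) through a chair transition state. The enol adds to the cation face syn to the new H-5 so that both ring-B bonds are equatorial on ring A, which gives the trans-decalin with the angular methyl axial, whereas the two ester-bearing centres form as mixtures and are erased in step 4. The step needs site selectivity (alkylation at the unsubstituted carbon of 5 and at the primary end of the allyl cation), secured by sterics on both partners, and C- over O-cyclisation, secured by bidentate tin chelation of the β-keto ester, which masks its oxygens, while the terminal alkyne is inert to the hard Lewis acid. The product is racemic because C5 is protonated on either face with equal probability.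

Step 4
Reactants: 7 rac-dimethyl (4aR,8aR)-1-(but-3-yn-1-yl)-5,5,8a-trimethyl-2-oxodecahydronaphthalene-1,3-dicarboxylate
Product: 8 rac-(1S,4aR,8aR)-1-(but-3-yn-1-yl)-5,5,8a-trimethyloctahydronaphthalen-2(1H)-one
Conditions: LiCl, H2O, DMSO, 150 °C; then NaOMe (cat.), MeOH, 25 °C
Reagents that add atoms: none
Why: Krapcho dealkoxycarbonylation removes both β-keto ester groups (chloride attacks each O-methyl and the carboxylates lose CO2), and methoxide then equilibrates the centre α to the ketone to the more stable epimer with the butynyl chain equatorial and cis to the angular methyl, which is the relative configuration of the target.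

Step 5
Reactants: 8 rac-(1S,4aR,8aR)-1-(but-3-yn-1-yl)-5,5,8a-trimethyloctahydronaphthalen-2(1H)-one; 9 (S)-N,S-dimethyl-S-phenylsulfoximine
Product: 11 (1S,2R,4aR,8aR)-1-(but-3-yn-1-yl)-5,5,8a-trimethyl-2-{[(S)-N-methyl-S-phenylsulfonimidoyl]methyl}decahydronaphthalen-2-ol, via lithiated sulfoximine 10 (not isolated)
Conditions: 9 (2.2 equiv), n-BuLi, THF, −78 °C; then 8, −78 °C; H2O quench; chromatographic separation of the two diastereomers
Reagents that add atoms: none
Why: 1,2-Addition of the α-lithiated sulfoximine to the ketone (first half of the Johnson sulfoximine methylenation, used here as a resolution), in which the reagent should add from the equatorial face anti to the axial angular methyl and its single sulfur configuration turns the two enantiomers of 8 into two separable diastereomers, the (1S,2R,4aR,8aR) adduct carrying the absolute configuration of the target (to be assigned by X-ray crystallography of the adduct).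

Step 6
Reactants: 11 (1S,2R,4aR,8aR)-1-(but-3-yn-1-yl)-5,5,8a-trimethyl-2-{[(S)-N-methyl-S-phenylsulfonimidoyl]methyl}decahydronaphthalen-2-ol
Product: 12 (1R,4aR,8aR)-1-(but-3-yn-1-yl)-5,5,8a-trimethyl-2-methylidenedecahydronaphthalene
Conditions: Al(Hg), THF–H2O–AcOH, 25 °C
Reagents that add atoms: none
Why: Reductive elimination of the β-hydroxysulfoximine (second half of the Johnson methylenation), in which two-electron cleavage of the C–S bond and loss of hydroxide give the exocyclic methylene under non-basic conditions, so the adjacent centre is not epimerised and the terminal alkyne is untouched.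

Step 7
Reactants: 12 (1R,4aR,8aR)-1-(but-3-yn-1-yl)-5,5,8a-trimethyl-2-methylidenedecahydronaphthalene
Product: 15 ent-copalol [(2E)-3-methyl-5-[(1R,4aR,8aR)-5,5,8a-trimethyl-2-methylidenedecahydronaphthalen-1-yl]pent-2-en-1-ol], via alkenyl dimethylalane 13 (not isolated), via lithium alkenyl butyl dimethylalanate 14 (not isolated)
Conditions: Me3Al, Cp2ZrCl2 (cat.), CH2Cl2, 0 to 25 °C; then n-BuLi, THF–hexane, −78 °C; (CH2O)n, 25 °C; aqueous work-up
Reagents that add atoms: trimethylaluminium, C[Al](C)C; formaldehyde (as paraformaldehyde), C=O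
Why: Negishi zirconium-catalysed carboalumination adds methyl and aluminium syn across the terminal alkyne with methyl at the internal carbon, which fixes the E trisubstituted alkene, and the derived alanate is hydroxymethylated by formaldehyde with retention, while the 1,1-disubstituted ring alkene should not react under these conditions.

Step 8
Reactants: 15 ent-copalol; 16 Meldrum's acid (2,2-dimethyl-1,3-dioxane-4,6-dione)
Product: 17 3-{[(2E)-3-methyl-5-[(1R,4aR,8aR)-5,5,8a-trimethyl-2-methylidenedecahydronaphthalen-1-yl]pent-2-en-1-yl]oxy}-3-oxopropanoic acid (target)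
Conditions: toluene, 90 °C
Reagents that add atoms: none
Why: Thermal alcoholysis of Meldrum's acid (acylation through ring opening with loss of acetone) gives the malonic half ester directly without added acid or base, so the allylic ester, the exocyclic alkene and all stereocentres stay intact.

Compound list
1 | β-cyclocitral, 2,6,6-trimethylcyclohex-1-ene-1-carbaldehyde | CC1=C(C=O)C(C)(C)CCC1 | starting material
2 | β-cyclogeraniol, (2,6,6-trimethylcyclohex-1-en-1-yl)methanol | CC1=C(CO)C(C)(C)CCC1 | intermediate
3 | dimethyl 3-oxopentanedioate | COC(=O)CC(=O)CC(=O)OC | starting material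
4 | 4-bromobut-1-yne | BrCCC#C | starting material
5 | dimethyl 2-(but-3-yn-1-yl)-3-oxopentanedioate (racemic, labile centre) | COC(=O)CC(=O)C(CCC#C)C(=O)OC | intermediate
6 | dimethyl 2-(but-3-yn-1-yl)-3-oxo-4-[(2,6,6-trimethylcyclohex-1-en-1-yl)methyl]pentanedioate (diastereomer mixture, not isolated) | COC(=O)C(CC1=C(C)CCCC1(C)C)C(=O)C(CCC#C)C(=O)OC | intermediate
7 | rac-dimethyl (4aR,8aR)-1-(but-3-yn-1-yl)-5,5,8a-trimethyl-2-oxodecahydronaphthalene-1,3-dicarboxylate (trans-fused, epimer mixture at C-1 and C-3) | COC(=O)C1C[C@@H]2C(C)(C)CCC[C@@]2(C)C(CCC#C)(C(=O)OC)C1=O | intermediate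
8 | rac-(1S,4aR,8aR)-1-(but-3-yn-1-yl)-5,5,8a-trimethyloctahydronaphthalen-2(1H)-one | O=C1CC[C@@H]2C(C)(C)CCC[C@@]2(C)[C@@H]1CCC#C | intermediate
9 | (S)-N,S-dimethyl-S-phenylsulfoximine | C[S@@](=O)(=NC)c1ccccc1 | starting material
10 | [(S)-N-methyl-S-phenylsulfonimidoyl]methyllithium (not isolated) | [Li]C[S@@](=O)(=NC)c1ccccc1 | intermediate
11 | (1S,2R,4aR,8aR)-1-(but-3-yn-1-yl)-5,5,8a-trimethyl-2-{[(S)-N-methyl-S-phenylsulfonimidoyl]methyl}decahydronaphthalen-2-ol | O[C@]1(C[S@@](=O)(=NC)c3ccccc3)CC[C@@H]2C(C)(C)CCC[C@@]2(C)[C@@H]1CCC#C | intermediate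
12 | (1R,4aR,8aR)-1-(but-3-yn-1-yl)-5,5,8a-trimethyl-2-methylidenedecahydronaphthalene | C=C1CC[C@@H]2C(C)(C)CCC[C@@]2(C)[C@@H]1CCC#C | intermediate
13 | dimethyl{(1E)-2-methyl-4-[(1R,4aR,8aR)-5,5,8a-trimethyl-2-methylidenedecahydronaphthalen-1-yl]but-1-en-1-yl}alane (not isolated) | C=C1CC[C@@H]2C(C)(C)CCC[C@@]2(C)[C@@H]1CC/C(C)=C/[Al](C)C | intermediate
14 | lithium butyl(dimethyl){(1E)-2-methyl-4-[(1R,4aR,8aR)-5,5,8a-trimethyl-2-methylidenedecahydronaphthalen-1-yl]but-1-en-1-yl}alanate (not isolated) | [Li+].C=C1CC[C@@H]2C(C)(C)CCC[C@@]2(C)[C@@H]1CC/C(C)=C/[Al-](C)(C)CCCC | intermediate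
15 | ent-copalol, (2E)-3-methyl-5-[(1R,4aR,8aR)-5,5,8a-trimethyl-2-methylidenedecahydronaphthalen-1-yl]pent-2-en-1-ol | C=C1CC[C@@H]2C(C)(C)CCC[C@@]2(C)[C@@H]1CC/C(C)=C/CO | intermediate
16 | Meldrum's acid, 2,2-dimethyl-1,3-dioxane-4,6-dione | CC1(C)OC(=O)CC(=O)O1 | starting material
17 | 3-{[(2E)-3-methyl-5-[(1R,4aR,8aR)-5,5,8a-trimethyl-2-methylidenedecahydronaphthalen-1-yl]pent-2-en-1-yl]oxy}-3-oxopropanoic acid | C=C1CC[C@@H]2C(C)(C)CCC[C@@]2(C)[C@@H]1CC/C(C)=C/COC(=O)CC(=O)O | target

Total step count: 8. Longest linear sequence: 7 steps (1 → 2 → 7 → 8 → 11 → 12 → 15 → 17, or equally from 3 through 5).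

Steps most likely to fail

Step 3 (Proposed new method). The two bond formations may not follow each other cleanly in one flask. The tertiary cation may be captured by an enol or ester oxygen of the ester-bearing C7 (enol ether or lactone formation) instead of by C9. The allyl cation may be attacked by the substituted α-carbon of 5, or ring closure between two fully substituted carbons may be too slow. The fallback uses known chemistry, runs stepwise with one ester fewer, sets out from 2 and 4 and comes back at 8. Compound 2 is converted with PBr3 (pyridine, Et2O, −10 °C) into 2-(bromomethyl)-1,3,3-trimethylcyclohex-1-ene F1. Methyl acetoacetate is alkylated with 4 (K2CO3, NaI, DMF) to methyl 2-acetylhex-5-ynoate F2. The polyanion of F2 (NaH, then n-BuLi, THF, 0 °C; the alkyne C–H is metalated as well) is alkylated at its terminal methyl by F1 (acetoacetate dianion γ-alkylation) to give methyl 2-(but-3-yn-1-yl)-3-oxo-5-(2,6,6-trimethylcyclohex-1-en-1-yl)pentanoate F3. F3 is cyclised with SnCl4 in CH2Cl2 (β-keto-ester-terminated cation–olefin cyclisation) to rac-methyl (4aR,8aR)-1-(but-3-yn-1-yl)-5,5,8a-trimethyl-2-oxodecahydronaphthalene-1-carboxylate F4. Krapcho dealkoxycarbonylation with equilibration as in step 4 then gives 8.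

Step 5. The basic sulfonimidoyl carbanion may enolise the hindered ketone instead of adding to it, or the two adducts may not separate well enough. The fallback sets out from 8, comes back at 12 and replaces steps 5 and 6. Ketalisation of 8 with (2R,3R)-butane-2,3-diol (TsOH, benzene, Dean–Stark) should give two diastereomeric dioxolanes: the (4R,5R)-4,5-dimethyl-1,3-dioxolane ketal of (1S,4aR,8aR)-8 F5 and the (4R,5R)-4,5-dimethyl-1,3-dioxolane ketal of (1R,4aS,8aS)-8 F6. These are separated by chromatography or crystallisation. Hydrolysis of F5 (aq. HCl, acetone) gives 8 as the single (1S,4aR,8aR) enantiomer, and Wittig methylenation (Ph3P=CH2, THF, reflux) gives 12.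

Step 7. Carbometalation may be incomplete or not regioselective, or the alkenyl aluminate may be captured poorly by paraformaldehyde. The fallback sets out from 12 and comes back at 15. Hydration of the terminal alkyne (Ph3PAuNTf2 cat., MeOH–H2O, 50 °C) gives 4-[(1R,4aR,8aR)-5,5,8a-trimethyl-2-methylidenedecahydronaphthalen-1-yl]butan-2-one F7. Horner–Wadsworth–Emmons olefination (triethyl phosphonoacetate, NaH, THF) gives, after removal of the minor Z isomer, ethyl (2E)-3-methyl-5-[(1R,4aR,8aR)-5,5,8a-trimethyl-2-methylidenedecahydronaphthalen-1-yl]pent-2-enoate F8. Reduction with DIBAL-H (CH2Cl2, −78 °C) gives 15.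

Further compounds
F1 | step 3 | 2-(bromomethyl)-1,3,3-trimethylcyclohex-1-ene | CC1=C(CBr)C(C)(C)CCC1
F2 | step 3 | methyl 2-acetylhex-5-ynoate | COC(=O)C(CCC#C)C(C)=O
F3 | step 3 | methyl 2-(but-3-yn-1-yl)-3-oxo-5-(2,6,6-trimethylcyclohex-1-en-1-yl)pentanoate | COC(=O)C(CCC#C)C(=O)CCC1=C(C)CCCC1(C)C
F4 | step 3 | rac-methyl (4aR,8aR)-1-(but-3-yn-1-yl)-5,5,8a-trimethyl-2-oxodecahydronaphthalene-1-carboxylate | O=C1CC[C@@H]2C(C)(C)CCC[C@@]2(C)C1(CCC#C)C(=O)OC
F5 | step 5 | (4R,5R)-4,5-dimethyl-1,3-dioxolane ketal of (1S,4aR,8aR)-1-(but-3-yn-1-yl)-5,5,8a-trimethyloctahydronaphthalen-2(1H)-one | C[C@H]1OC2(CC[C@@H]3C(C)(C)CCC[C@@]3(C)[C@@H]2CCC#C)O[C@@H]1C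
F6 | step 5 | (4R,5R)-4,5-dimethyl-1,3-dioxolane ketal of (1R,4aS,8aS)-1-(but-3-yn-1-yl)-5,5,8a-trimethyloctahydronaphthalen-2(1H)-one | C[C@H]1OC2(CC[C@H]3C(C)(C)CCC[C@]3(C)[C@H]2CCC#C)O[C@@H]1C
F7 | step 7 | 4-[(1R,4aR,8aR)-5,5,8a-trimethyl-2-methylidenedecahydronaphthalen-1-yl]butan-2-one | C=C1CC[C@@H]2C(C)(C)CCC[C@@]2(C)[C@@H]1CCC(C)=O
F8 | step 7 | ethyl (2E)-3-methyl-5-[(1R,4aR,8aR)-5,5,8a-trimethyl-2-methylidenedecahydronaphthalen-1-yl]pent-2-enoate | C=C1CC[C@@H]2C(C)(C)CCC[C@@]2(C)[C@@H]1CC/C(C)=C/C(=O)OCC
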